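**Retrosynthetic overview**

1. The plan rests on C16 of ring D (C8, C14, C13, C16, C15): a methyl carbinol carbon bonded to the bridgehead C13, with its hydroxyl cis to C12. This is the retron of an aldol between a C13 enolate of a C12 ketone and the methyl ketone of an acetonyl arm on C8.
2. Ring A and the 19,10-lactone are taken apart first: C7 ester cleavage, C3 ketone reduction, C3–C4 (lactone-enolate aldol), C4–CH3, C10–C1 (allyl addition and lactonisation) and C5–C4 (alkylation of a C10 ketone).
3. Ring D is then opened at C13–C16 (copper hydride reductive aldol), which leads to a cis-hydrindane C12 enone (C13=C14) with a C8 acetonyl arm, the C7 ester and a C10 dioxolane.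
4. The enone position is secured from a cross-conjugated C12 dienone: zinc removes C9=C11 as part of a C10/C12 ene-dione, so only C13=C14 remains. C7 comes from carbonylation of a C6 enol triflate and the C10 ketone from oxidation of the doubly allylic C10.
5. Rings B and C and the quaternary C8 come from a proline-catalysed annulation of 2-methallylcyclopentane-1,3-dione with methyl vinyl ketone. Order of ring formation: B (starting material), C, D, lactone, A.

Key step: step 11

Remark: gibberellane numbering (ring A C1–C5 and C10; ring B C5, C6, C8–C10; ring C C8, C9, C11–C14; ring D C8, C13–C16) is used for every intermediate. C4 in 26–29 and C3 in 30 are carried as epimer mixtures because both centres are set again in steps 20 and 22.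

**Route**

Step 1
Reactants: 1 cyclopentane-1,3-dione; 2 3-bromo-2-methylpropene
Product: 3 2-(2-methylprop-2-enyl)cyclopentane-1,3-dione
Conditions: KOH, H2O, Cu powder (cat.), 50 °C
Reagents that add atoms: none
Why: C-alkylation of the 1,3-dione enolate by the allylic bromide in water, where solvation of the enolate oxygens favours attack through carbon; no stereocentre is formed.

Step 2
Reactants: 3 2-(2-methylprop-2-enyl)cyclopentane-1,3-dione; 4 methyl vinyl ketone
Product: 5 2-(2-methylprop-2-enyl)-2-(3-oxobutyl)cyclopentane-1,3-dione
Conditions: AcOH (cat.), H2O, 70 °C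
Reagents that add atoms: none
Why: Michael addition of the 2-substituted 1,3-dione to the vinyl ketone, the first half of a Robinson annulation, should give the prochiral triketone.

Step 3
Reactants: 5 triketone
Product: 7 bicyclic enedione (C6 ketone; C12 enone with C9=C11; methallyl on C8), via ketol 6 (not isolated)
Conditions: (S)-proline (30 mol %), DMF, 25 °C; then TsOH·H2O (cat.), PhMe, 60 °C
Reagents that add atoms: none
Why: Hajos–Parrish–Eder–Sauer–Wiechert reaction, in which the (S)-proline enamine of the side-chain ketone adds to one of the two enantiotopic ring carbonyls and so fixes the quaternary C8 in the sense known for the 7a-methyl series, followed by acid dehydration of ketol 6.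

Step 4
Reactants: 7 bicyclic enedione
Product: 8 cross-conjugated dienone (C9=C11 and C13=C14 on the C12 ketone; C6 ketone unchanged)
Conditions: DDQ, 1,4-dioxane, 90 °C
Reagents that add atoms: none
Why: Quinone dehydrogenation of the enone through its cross-conjugated dienol at the only α' position, C13–C14, as in the conversion of steroidal 4-en-3-ones into 1,4-dien-3-ones, which leaves a saturated five-ring ketone untouched.

Step 5
Reactants: 8 cross-conjugated dienone
Product: 9 C6 enol triflate (C5=C6–OTf)
Conditions: KN(SiMe3)2, PhNTf2, THF, –78 °C
Reagents that add atoms: N-phenylbis(trifluoromethanesulfonimide), O=S(=O)(N(c1ccccc1)S(=O)(=O)C(F)(F)F)C(F)(F)F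
Why: Kinetic enolisation of the saturated C6 ketone can only occur at C5 (C8 is quaternary and the dienone has no α'-hydrogen left), and O-sulfonylation of that enolate gives the enol triflate.

Step 6
Reactants: 9 C6 enol triflate
Product: 10 methyl ester (C7 on C6; C5=C6; C12 dienone)
Conditions: CO (1 atm), MeOH, Pd(OAc)2 (5 mol %), PPh3, Et3N, DMF, 50 °C
Reagents that add atoms: carbon monoxide, [C-]#[O+]; methanol, CO
Why: Palladium-catalysed methoxycarbonylation of the enol triflate (oxidative addition, CO insertion, methanolysis) installs C7 as the methyl ester.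

Step 7
Reactants: 10 methyl ester
Product: 11 C10 ketone (C10/C12 dione with C5=C6, C9=C11 and C13=C14)
Conditions: tBuOOH (70 % aq), dirhodium tetrakis(caprolactamate) Rh2(C6H10NO)4 (1 mol %), ClCH2CH2Cl, 40 °C
Reagents that add atoms: tert-butyl hydroperoxide, CC(C)(C)OO
Why: Rhodium-catalysed allylic oxidation of the γ-methylene of an unsaturated carbonyl compound; C10 is doubly allylic and γ to both the ester and the dienone carbonyl, so hydrogen abstraction by tert-butylperoxyl radicals should occur there.

Step 8
Reactants: 11 C10 ketone
Product: 12 cis-hydrindane diketone (C10 ketone; C12 enone with C13=C14; C6 ester cis to the methallyl arm)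
Conditions: Zn dust, AcOH, 25 °C
Reagents that add atoms: none
Why: Dissolving-metal reduction of ene-1,4-dicarbonyl units, which saturates C9=C11 (between the C10 and C12 ketones) and C5=C6 (between the C10 ketone and the ester) but not the simple C13=C14 enone; C9, α to the C10 ketone, should settle as the more stable cis-hydrindanone, and C6 is protonated (and, as an ester α-centre, can be equilibrated) to put the ester on the convex face cis to the methallyl arm.

Step 9
Reactants: 12 cis-hydrindane diketone
Product: 13 C10 dioxolane
Conditions: (Me3SiOCH2)2, Me3SiOTf (5 mol %), CH2Cl2, –78 → –20 °C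
Reagents that add atoms: 1,2-bis(trimethylsilyloxy)ethane, C[Si](C)(C)OCCO[Si](C)(C)C
Why: Noyori ketalisation is selective for the saturated C10 ketone over the conjugated C12 ketone and is mild enough for the 1,1-disubstituted alkene.

Step 10
Reactants: 13 C10 dioxolane
Product: 15 cis-hydrindane C12 enone with C8 acetonyl arm; C7 methyl ester; C10 dioxolane, via ozonide 14 (not isolated)
Conditions: O3, CH2Cl2, –78 °C (stopped when 13 is consumed); then Me2S, –78 → 25 °C
Reagents that add atoms: ozone, [O-][O+]=O
Why: Ozonolysis is chemoselective because the electron-rich 1,1-disubstituted alkene reacts far faster than the electron-poor enone double bond, and reductive work-up of ozonide 14 gives the methyl ketone.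

Step 11
Reactants: 15 cis-hydrindane enone with acetonyl arm
Product: 17 tricyclic ketol (rings B, C and D; C12 ketone; C16 tertiary alcohol), via copper enolate 16 (not isolated)
Conditions: [(Ph3P)CuH]6 (0.4 equiv), PhMe, –40 → 0 °C; then aq NH4Cl
Reagents that add atoms: none
Why: Conjugate delivery of hydride from copper to C14 of the C12 enone generates copper enolate 16 with its double bond between C12 and C13 and none of the C11 isomer, and this enolate adds to the C16 carbonyl of the acetonyl arm to form the C13–C16 bond; the closest known reaction type is the copper hydride reductive aldol cyclisation of keto enones to β-hydroxy ketones. Ring D (C8, C14, C13, C16, C15) closes in the 5-(enolexo)-exo-trig mode from the ring C conformer that holds the acetonyl arm axial, which turns the cis-hydrindane into the bicyclo[3.2.1]octane. The configuration of the new bridgehead C13 is dictated by C8, because the two-carbon bridge C15–C16 can span C8 and C13 only on the face of ring C that carries the arm. The C16 carbinol configuration should come from a closed transition state in which one copper centre bridges the enolate oxygen and the acceptor carbonyl oxygen, so that the new hydroxyl points to the C12 carbonyl (cis on ring D) and the methyl group to the outside of the bicycle, which is the arrangement of the target. The step needs 1,4- over 1,2-reduction and must leave the methyl ketone, the ester and the dioxolane unreduced, which the soft phosphine-bound hydride and the low temperature secure. Loss of water from the product would require a bridgehead double bond at C13 and is not expected.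

Step 12
Reactants: 17 tricyclic ketol
Product: 18 C12 tosylhydrazone
Conditions: TsNHNH2, MeOH, 50 °C
Reagents that add atoms: p-toluenesulfonohydrazide, Cc1ccc(cc1)S(=O)(=O)NN
Why: Condensation of the C12 ketone with the sulfonyl hydrazide, in which ester and dioxolane do not react and the neutral medium avoids retro-aldol opening of the ketol.

Step 13
Reactants: 18 C12 tosylhydrazone
Product: 19 C12-deoxy compound (C12 methylene; C16 alcohol; C10 dioxolane; C7 ester)
Conditions: catecholborane, CHCl3, 0 °C; then NaOAc·3H2O, 60 °C
Reagents that add atoms: none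
Why: Caglioti-type tosylhydrazone reduction, in which the borane reduces the C=N bond and acetate-induced loss of sulfinate and nitrogen from the resulting diazene leaves a methylene at C12 without touching C13, the ester or the dioxolane.

Step 14
Reactants: 19 C12-deoxy compound
Product: 20 C10 ketone
Conditions: PPTS (cat.), acetone/H2O, 55 °C
Reagents that add atoms: water, O
Why: Mild acid-catalysed hydrolysis of the dioxolane frees the C10 ketone under conditions that the tertiary C16 alcohol tolerates.

Step 15
Reactants: 20 C10 ketone; 21 methyl bromoacetate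
Product: 22 keto diester (methoxycarbonylmethyl arm on C5, trans to the C6 ester)
Conditions: LiN(iPr)2 (2.2 equiv), THF, –78 °C; then 21, –78 → –30 °C
Reagents that add atoms: none
Why: Kinetic enolate alkylation, in which the C10 ketone is deprotonated at the methylene C5 and not at the hindered ring-fusion carbon C9 (the second equivalent of base covers the C16 hydroxyl), and the SN2 step occurs anti to the neighbouring C6 ester, which is also the more stable arrangement at this epimerisable centre.

Step 16
Reactants: 22 keto diester; 23 allyl bromide
Product: 25 19,10-γ-lactone with C10 allyl group (C4 still a methylene), via hydroxy diester 24 (not isolated)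
Conditions: Zn dust, THF/sat. aq NH4Cl, 25 °C; then PPTS (cat.), PhMe, 50 °C
Reagents that add atoms: none
Why: Barbier allylation, in which the allylzinc reagent adds to the C10 ketone but not to the esters and should attack from the face opposite the two α-substituents (C11 on C9 and the arm on C5), so that the new hydroxyl is cis to the C5 arm and closes the γ-lactone with loss of methanol.

Step 17
Reactants: 25 allyl lactone
Product: 26 C4-methyl lactone
Conditions: LiN(iPr)2 (2.1 equiv), THF, –78 °C; then MeI
Reagents that add atoms: iodomethane, CI
Why: Lactone enolate alkylation (the lactone α-position is more acidic and far less hindered than C6 of the ester), in which the configuration of C4 does not matter because C4 is enolised again in step 20.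

Step 18
Reactants: 26 C4-methyl lactone
Product: 28 primary alcohol at C3, via alkylborane 27 (not isolated)
Conditions: 9-BBN, THF, 25 °C; then 30 % H2O2, aq NaOAc, 0 °C
Reagents that add atoms: hydrogen peroxide, OO
Why: Anti-Markovnikov hydroboration of the terminal alkene with a dialkylborane that does not reduce lactones or esters, followed by oxidation of the carbon–boron bond.

Step 19
Reactants: 28 primary alcohol
Product: 29 C3 aldehyde
Conditions: Dess–Martin periodinane, NaHCO3, CH2Cl2, 25 °C
Reagents that add atoms: none
Why: Dess–Martin oxidation of the primary alcohol under buffered conditions, which cannot oxidise the tertiary C16 alcohol.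

Step 20
Reactants: 29 C3 aldehyde
Product: 30 tetracyclic β-hydroxy lactone (ring A closed; methyl ester of the target as a mixture of C3 epimers)
Conditions: NaOMe (0.1 M), MeOH, 25 °C, 5 mM in 29
Reagents that add atoms: none
Why: Intramolecular aldol addition in the 6-(enolexo)-exo-trig mode of the C4 lactone enolate to the C3 aldehyde, the equilibrium through which 3-hydroxy gibberellin lactones epimerise in base; the quaternary C4 is set by the lactone bridge, since C3 can bond only to the face of C4 that carries C1, and C3 forms as an epimer mixture.

Step 21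
Reactants: 30 tetracyclic β-hydroxy lactone
Product: 31 3-ketone
Conditions: Dess–Martin periodinane, NaHCO3, CH2Cl2, 25 °C
Reagents that add atoms: none
Why: Dess–Martin oxidation converges both C3 epimers on one ketone, whose α-carbon C4 is quaternary and cannot epimerise.

Step 22
Reactants: 31 3-ketone
Product: 32 methyl ester of the target (axial 3β alcohol)
Conditions: K[BH(sBu)3], THF, –78 °C; then aq NH4Cl
Reagents that add atoms: none
Why: Bulky trialkylborohydride reduction, in which hydride enters along the equatorial trajectory and should give the axial alcohol anti to the lactone bridge on C4, while lactone and ester are not reduced at –78 °C.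

Step 23
Reactants: 32 methyl ester of the target
Product: 33 target acid
Conditions: LiSPr, HMPA, 25 °C; then 1 M HCl to pH 3
Reagents that add atoms: none
Why: SN2 demethylation of the hindered C7 methyl ester by thiolate avoids hydroxide, which would epimerise C3 by retro-aldol reaction, and does not cleave the tertiary-alkyl lactone.

**Compound list**

1 | cyclopentane-1,3-dione | O=C1CCC(=O)C1 | starting material
2 | 3-bromo-2-methylpropene | CC(=C)CBr | starting material
3 | 2-(2-methylprop-2-enyl)cyclopentane-1,3-dione | CC(=C)CC1C(=O)CCC1=O | intermediate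
4 | methyl vinyl ketone | CC(=O)C=C | starting material
5 | 2-(2-methylprop-2-enyl)-2-(3-oxobutyl)cyclopentane-1,3-dione | CC(=C)CC1(CCC(C)=O)C(=O)CCC1=O | intermediate
6 | cis-fused ketol: 3a-hydroxy-7a-(2-methylprop-2-enyl)hexahydroindene-1,5-dione, C9 hydroxyl cis to the methallyl group on C8 | CC(=C)C[C@]12CCC(=O)C[C@@]1(O)CCC2=O | intermediate
7 | (7aR)-7a-(2-methylprop-2-enyl)-2,3,7,7a-tetrahydro-1H-indene-1,5(6H)-dione (C6 ketone, C12 enone with C9=C11; C8 as delivered by (S)-proline) | CC(=C)C[C@]12CCC(=O)C=C1CCC2=O | intermediate
8 | 7a-(2-methylprop-2-enyl)-2,3-dihydro-1H-indene-1,5(7aH)-dione (C12 dienone with C9=C11 and C13=C14, C6 ketone) | CC(=C)C[C@]12C=CC(=O)C=C1CCC2=O | intermediate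
9 | C6 enol triflate of 8 (C5=C6–OSO2CF3) | CC(=C)C[C@]12C=CC(=O)C=C1CC=C2OS(=O)(=O)C(F)(F)F | intermediate
10 | methyl 7a-(2-methylprop-2-enyl)-5-oxo-5,7a-dihydro-3H-indene-1-carboxylate (C7 ester on C6, C5=C6, C12 dienone) | CC(=C)C[C@]12C=CC(=O)C=C1CC=C2C(=O)OC | intermediate
11 | C10 ketone of 10 (C10/C12 dione with C5=C6, C9=C11, C13=C14) | CC(=C)C[C@]12C=CC(=O)C=C1C(=O)C=C2C(=O)OC | intermediate
12 | cis-hydrindane: C10 ketone, C12 enone (C13=C14), H9 cis to the methallyl arm on C8, C6 ester cis to that arm | O=C1[C@@H]2CC(=O)C=C[C@]2(CC(C)=C)[C@@H](C(=O)OC)C1 | intermediate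
13 | C10 ethylene ketal of 12 | O1CCOC12[C@@H]3CC(=O)C=C[C@]3(CC(C)=C)[C@@H](C(=O)OC)C2 | intermediate
14 | ozonide of 13 (3-methyl-1,2,4-trioxolan-3-ylmethyl arm on C8, both epimers at the trioxolane carbon) | O1CCOC12[C@@H]3CC(=O)C=C[C@]3(CC4(C)OCOO4)[C@@H](C(=O)OC)C2 | intermediate
15 | cis-hydrindane C12 enone (C13=C14) with acetonyl arm on C8, C7 methyl ester on C6 (cis to the arm), C10 dioxolane | O1CCOC12[C@@H]3CC(=O)C=C[C@]3(CC(C)=O)[C@@H](C(=O)OC)C2 | intermediate
16 | copper enolate of 15 (C12–O–Cu, C12=C13, C14 methylene; phosphine ligands omitted) | O1CCOC12[C@@H]3CC(O[Cu])=CC[C@]3(CC(C)=O)[C@@H](C(=O)OC)C2 | intermediate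
17 | tricyclic ketol: rings B, C and D, C12 ketone, C16 tertiary alcohol with hydroxyl cis to C12 on ring D, C10 dioxolane, C7 methyl ester | O1CCOC12[C@@H]3CC(=O)[C@@H]4C[C@]3(C[C@]4(C)O)[C@@H](C(=O)OC)C2 | intermediate
18 | C12 tosylhydrazone of 17 | O1CCOC12[C@@H]3CC(=NNS(=O)(=O)c5ccc(C)cc5)[C@@H]4C[C@]3(C[C@]4(C)O)[C@@H](C(=O)OC)C2 | intermediate
19 | C12-deoxy compound (C12 methylene, C16 alcohol, C10 dioxolane, C7 ester) | O1CCOC12[C@@H]3CC[C@@H]4C[C@]3(C[C@]4(C)O)[C@@H](C(=O)OC)C2 | intermediate
20 | C10 ketone of the B/C/D tricycle | O=C1[C@@H]2CC[C@@H]3C[C@]2(C[C@]3(C)O)[C@@H](C(=O)OC)C1 | intermediate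
21 | methyl bromoacetate | COC(=O)CBr | starting material
22 | keto diester: methoxycarbonylmethyl arm (C4, C19) on C5, trans to the C6 ester | O=C1[C@@H]2CC[C@@H]3C[C@]2(C[C@]3(C)O)[C@@H](C(=O)OC)[C@@H]1CC(=O)OC | intermediate
23 | allyl bromide | C=CCBr | starting material
24 | hydroxy diester: allyl group (C1–C3) and hydroxyl on C10, hydroxyl cis to the C5 arm | C=CC[C@@]1(O)[C@@H]2CC[C@@H]3C[C@]2(C[C@]3(C)O)[C@@H](C(=O)OC)[C@@H]1CC(=O)OC | intermediate
25 | 19,10-γ-lactone cis-fused to ring B, allyl on C10, C4 methylene | O=C1O[C@]2(CC=C)[C@@H]3CC[C@@H]4C[C@]3(C[C@]4(C)O)[C@@H](C(=O)OC)[C@@H]2C1 | intermediate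
26 | C4-methyl lactone (C4 epimers; drawn with the methyl trans to C6) | O=C1O[C@]2(CC=C)[C@@H]3CC[C@@H]4C[C@]3(C[C@]4(C)O)[C@@H](C(=O)OC)[C@@H]2[C@H]1C | intermediate
27 | B-alkyl-9-borabicyclo[3.3.1]nonane adduct of 26 (boron on C3) | O=C1O[C@]2(CCCB5C6CCCC5CCC6)[C@@H]3CC[C@@H]4C[C@]3(C[C@]4(C)O)[C@@H](C(=O)OC)[C@@H]2[C@H]1C | intermediate
28 | primary alcohol (3-hydroxypropyl on C10) | O=C1O[C@]2(CCCO)[C@@H]3CC[C@@H]4C[C@]3(C[C@]4(C)O)[C@@H](C(=O)OC)[C@@H]2[C@H]1C | intermediate
29 | aldehyde (3-oxopropyl on C10) | O=C1O[C@]2(CCC=O)[C@@H]3CC[C@@H]4C[C@]3(C[C@]4(C)O)[C@@H](C(=O)OC)[C@@H]2[C@H]1C | intermediate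
30 | methyl ester of the target as a mixture of C3 epimers (ring A closed, C4 quaternary) | C[C@@]12C(=O)O[C@]3(CCC1O)[C@@H]1CC[C@@H]4C[C@]1(C[C@]4(C)O)[C@@H](C(=O)OC)[C@@H]32 | intermediate
31 | 3-ketone (3-oxo methyl ester) | C[C@@]12C(=O)O[C@]3(CCC1=O)[C@@H]1CC[C@@H]4C[C@]1(C[C@]4(C)O)[C@@H](C(=O)OC)[C@@H]32 | intermediate
32 | methyl ester of the target (axial 3β hydroxyl, cis to the C4 methyl and anti to the lactone bridge) | C[C@@]12C(=O)O[C@]3(CC[C@@H]1O)[C@@H]1CC[C@@H]4C[C@]1(C[C@]4(C)O)[C@@H](C(=O)OC)[C@@H]32 | intermediate
33 | CNP0343121.3 (3,16-dihydroxy 19,10-lactone 7-acid) | C[C@@]12C(=O)O[C@]3(CC[C@@H]1O)[C@@H]1CC[C@@H]4C[C@]1(C[C@]4(C)O)[C@@H](C(=O)O)[C@@H]32 | target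

**Step count and risks**

Total step count: 23. Longest linear sequence: 23 steps (1 to 33).

Steps most likely to fail:

- Step 11 (key step). Copper enolate 16 may be protonated before it cyclises, or it may add through an open transition state with poor facial selectivity at C16. The fallback separates enolate formation from the aldol addition. Setting out from 15, rhodium-catalysed 1,4-hydrosilylation of the enone ((Ph3P)3RhCl, Et3SiH, PhH, 50 °C) should give the C12 triethylsilyl enol ether F1 with the double bond again fixed at C12=C13. A fluoride-released intramolecular Mukaiyama-type aldol addition to the C16 ketone (Bu4NF, THF, –78 °C) then closes ring D, and the route is rejoined at 17.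

- Step 16. Poor facial selectivity of the allyl addition to the C10 ketone would give the C10 epimer, whose hydroxyl is trans to the C5 arm and cannot lactonise. The fallback makes the C10–O bond before the C10–C1 bond, so that C5 dictates C10. Setting out from 20, alkylation as in step 15 but with benzyl bromoacetate gives the benzyl ester F2. Hydrogenolysis (H2, Pd/C, EtOAc) gives the keto acid F3, which is in equilibrium with its hydroxy lactone. Hosomi–Sakurai allylation of the acyloxycarbenium ion derived from it (allyltrimethylsilane, BF3·OEt2, CH2Cl2, –78 °C) can deliver the allyl group only to the face that keeps the lactone cis-fused to ring B, and this returns to 25.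

- Step 7. Hydrogen abstraction may also occur at the allylic positions of the methallyl arm, and the oxidation may stop at the mixed C10 tert-butyl peroxide or degrade the dienone. The fallback uses the acidity of the C10 hydrogens instead of their weak C–H bond. Setting out from 10, deprotonation with DBU under O2 in the presence of P(OEt)3 (MeCN, 0 °C) should hydroxylate the extended enolate at its γ-carbon and give the C10 alcohol F4. Dess–Martin oxidation of F4 then gives 11.

Further compounds
F1 | step 11 | C12 triethylsilyl enol ether of 15 (C12=C13) | O1CCOC12[C@@H]3CC(O[Si](CC)(CC)CC)=CC[C@]3(CC(C)=O)[C@@H](C(=O)OC)C2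
F2 | step 16 | benzyl ester analogue of 22 (benzyloxycarbonylmethyl arm on C5) | O=C1[C@@H]2CC[C@@H]3C[C@]2(C[C@]3(C)O)[C@@H](C(=O)OC)[C@@H]1CC(=O)OCc1ccccc1
F3 | step 16 | keto acid (carboxymethyl arm on C5, C10 ketone) | O=C1[C@@H]2CC[C@@H]3C[C@]2(C[C@]3(C)O)[C@@H](C(=O)OC)[C@@H]1CC(=O)O
F4 | step 7 | C10 alcohol of 10 | CC(=C)C[C@]12C=CC(=O)C=C1C(O)C=C2C(=O)OC
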